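## Retrosynthetic overview

1. Target ⇐ C15 desilylation and O8 methacrylation of an 8-hydroxy germacranolide that already carries the O9 isovalerate.
2. Ten-membered carbocycle and α-methylene-γ-lactone ⇐ one CrCl2-mediated intramolecular allylation/lactonization (C6–C7 bond) of an enal–allylic chloride.
3. 3(2H)-Furanone and quaternary C10 ⇐ AuCl3-catalysed carbonyl–alkyne heterocyclization with 1,2-methyl shift of a 2-silyloxy-2-alkynyl ketone; the carbinol stereocentre (C1) is relayed to C10.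
4. C8–C9 bond with the isovalerate in place ⇐ three-component coupling of an α-diazoketone, 3-methylbutanoic acid and a (Z)-2-(chloromethyl)-4-oxobutenoate; the diazoketone ⇐ Sonogashira union of a (Z)-iodoalkene with an (S)-α-ketol from butane-2,3-dione.
5. Ring order: furanone first (step 11), then carbocycle and lactone together (step 13).

Assumption: germacranolide numbering is used (C1 furanone C=O, C2=C3, C3–O–C10 bridge, C4=C5, C6 lactone O-carbon, C7, C8, C9, C10 with methyl C14, C11=C13, C12 lactone C=O, C15 CH2OH), and the target is the drawn (4Z,6R,7S,8S,9R,10S) enantiomer.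

## Route

Step 1
Reactants: 1 but-2-yne-1,4-diol
Product: 2 4-[(tert-butyldiphenylsilyl)oxy]but-2-yn-1-ol
Conditions: NaH (1.0 equiv), THF, 0 °C; tert-butyl(chloro)diphenylsilane (1.0 equiv), 0 °C → rt
Reagents that add atoms: tert-butyl(chloro)diphenylsilane, CC(C)(C)[Si](Cl)(c1ccccc1)c1ccccc1
Why: O-silylation of the sparingly soluble monosodium alkoxide of a symmetric diol gives the mono-ether selectively; no stereocentre is involved.

Step 2
Reactants: 2 4-[(tert-butyldiphenylsilyl)oxy]but-2-yn-1-ol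
Product: 3 (Z)-4-[(tert-butyldiphenylsilyl)oxy]-3-iodobut-2-en-1-ol
Conditions: NaAlH2(OCH2CH2OMe)2, THF, 0 °C → rt; then iodine (I2), THF, −78 → 0 °C
Reagents that add atoms: iodine, [I][I]
Why: Hydroxyl-directed trans-hydroalumination of the propargylic alcohol and iodinolysis of the vinylalane with retention give only the (Z)-iodoalkene, which fixes the C4=C5 geometry (C3 and C6 cis).

Step 3
Reactants: 4 2,2-dimethoxyacetaldehyde, 5 methyl prop-2-enoate
Product: 6 methyl 2-(1-hydroxy-2,2-dimethoxyethyl)prop-2-enoate (racemic)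
Conditions: DABCO (0.5 equiv), 1,4-dioxane/H2O 1:1, rt
Reagents that add atoms: none
Why: Morita–Baylis–Hillman reaction of an activated α,α-dialkoxy aldehyde with an acrylate; the racemic carbinol centre is removed in step 4.

Step 4
Reactants: 6 methyl 2-(1-hydroxy-2,2-dimethoxyethyl)prop-2-enoate
Product: 8 methyl (Z)-2-(chloromethyl)-4-oxobut-2-enoate, via chloro acetal 7 (not isolated)
Conditions: SOCl2, CH2Cl2, 0 °C → rt; then 2 M HCl, acetone, rt; used fresh
Reagents that add atoms: thionyl chloride, O=S(Cl)Cl; water, O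
Why: Chlorination of the Baylis–Hillman alcohol with allylic transposition (SNi′) gives the thermodynamic (Z)-2-(chloromethyl)enoate, and acetal hydrolysis then frees the aldehyde without touching the allylic chloride.

Step 5
Reactants: 9 butane-2,3-dione (3 equiv), 10 ethynyltrimethylsilane
Product: 12 (S)-3-hydroxy-3-methylpent-4-yn-2-one, via TMS-alkynyl ketol 11 (not isolated)
Conditions: Zn(OTf)2 (20 mol %), 2-(dimethylamino)-1-(4-nitrophenyl)-3-[(tert-butyldimethylsilyl)oxy]propan-1-ol (22 mol %; the (1S,2S) or (1R,2R) antipode that gives the S product), Et3N (30 mol %), toluene, 23–40 °C, slow addition of 9; then K2CO3 (10 mol %), MeOH, 0 °C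
Reagents that add atoms: none
Why: Proposed new method: the zinc acetylide formed with Zn(OTf)2/Et3N and held by the chiral amino alkoxide adds to one enantiotopic carbonyl face of butane-2,3-dione, which chelates zinc through both oxygens as an α-keto ester does, and a second addition is suppressed because the product zinc alkoxide is a hindered α-quaternary ketone; the closest known reaction type is the Zn(OTf)2/amino alcohol enantioselective alkynylation of α-keto esters, extended here to a symmetric 1,2-diketone, and it sets the (S)-carbinol centre that later becomes C10.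

Step 6
Reactants: 3 (Z)-4-[(tert-butyldiphenylsilyl)oxy]-3-iodobut-2-en-1-ol, 12 (S)-3-hydroxy-3-methylpent-4-yn-2-one
Product: 13 (3S,6E)-6-{[(tert-butyldiphenylsilyl)oxy]methyl}-3,8-dihydroxy-3-methyloct-6-en-4-yn-2-one
Conditions: Pd(PPh3)2Cl2 (3 mol %), CuI (6 mol %), Et3N (3 equiv), THF, rt
Reagents that add atoms: none
Why: Sonogashira coupling proceeds with retention of alkene geometry (the descriptor becomes E only through a priority change) and tolerates both free hydroxyls.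

Step 7
Reactants: 13 (3S,6E)-6-{[(tert-butyldiphenylsilyl)oxy]methyl}-3,8-dihydroxy-3-methyloct-6-en-4-yn-2-one
Product: 14 (3S,6E)-6-{[(tert-butyldiphenylsilyl)oxy]methyl}-3-methyl-3,8-bis[(triethylsilyl)oxy]oct-6-en-4-yn-2-one
Conditions: triethylsilyl trifluoromethanesulfonate (2.4 equiv), 2,6-lutidine (3 equiv), CH2Cl2, −78 → 0 °C
Reagents that add atoms: triethylsilyl trifluoromethanesulfonate, CC[Si](CC)(CC)OS(=O)(=O)C(F)(F)F
Why: Silyl triflate silylation protects the primary allylic and the hindered tertiary propargylic hydroxyl in one operation, which blocks enynol-to-furan cyclization, α-ketol isomerization and carbene O–H insertion later on.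

Step 8
Reactants: 14 (3S,6E)-6-{[(tert-butyldiphenylsilyl)oxy]methyl}-3-methyl-3,8-bis[(triethylsilyl)oxy]oct-6-en-4-yn-2-one
Product: 16 (3S,6E)-6-{[(tert-butyldiphenylsilyl)oxy]methyl}-1-diazo-3-methyl-3,8-bis[(triethylsilyl)oxy]oct-6-en-4-yn-2-one, via trifluoroacetyl diketone 15 (not isolated)
Conditions: LiN(SiMe3)2 (1.1 equiv), THF, −78 °C; CF3CO2CH2CF3 (1.2 equiv); then methanesulfonyl azide (1.5 equiv), Et3N, H2O (1 equiv), MeCN, rt
Reagents that add atoms: methanesulfonyl azide, CS(=O)(=O)N=[N+]=[N-]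
Why: Detrifluoroacetylative diazo transfer (Danheiser): the only enolizable position is trifluoroacetylated (Claisen condensation) and Regitz diazo transfer to the 1,3-diketone expels the trifluoroacetyl group.

Step 9
Reactants: 16 (3S,6E)-6-{[(tert-butyldiphenylsilyl)oxy]methyl}-1-diazo-3-methyl-3,8-bis[(triethylsilyl)oxy]oct-6-en-4-yn-2-one, 17 3-methylbutanoic acid (1.5 equiv), 8 methyl (Z)-2-(chloromethyl)-4-oxobut-2-enoate (1.5 equiv)
Product: 18 methyl (2Z,4S,5R,7S,10E)-10-{[(tert-butyldiphenylsilyl)oxy]methyl}-2-(chloromethyl)-4-hydroxy-7-methyl-5-[(3-methylbutanoyl)oxy]-6-oxo-7,12-bis[(triethylsilyl)oxy]dodeca-2,10-dien-8-ynoate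
Conditions: Rh2(OAc)4 (2 mol %), 3,3′-bis(2,4,6-triisopropylphenyl)-1,1′-binaphthyl-2,2′-diyl hydrogen phosphate (10 mol %, the antipode matched to 8S,9R), 4 Å molecular sieves, CH2Cl2, −20 °C, slow addition of 16
Reagents that add atoms: none
Why: Proposed new method: Rh2(OAc)4 turns the diazoketone into a carbenoid that is captured by the O–H of 3-methylbutanoic acid to give an α-acyloxy enol (protic oxonium ylide), and before its 1,2-proton shift the chiral phosphoric acid hydrogen-bonds this enol and the electron-poor enal and delivers the enol to the aldehyde in a closed aldol transition state, giving the syn adduct with catalyst-controlled face selectivity (8S,9R) and forming the C8–C9 bond; the closest known reaction type is the Rh2(OAc)4/chiral phosphoric acid three-component trapping of protic onium ylides (diazo compound plus alcohol, water or carboxylic acid) by imines or activated carbonyl compounds, not yet shown for an acceptor-only diazoketone with an aliphatic acid and an enal.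

Step 10
Reactants: 18 methyl (2Z,4S,5R,7S,10E)-10-{[(tert-butyldiphenylsilyl)oxy]methyl}-2-(chloromethyl)-4-hydroxy-7-methyl-5-[(3-methylbutanoyl)oxy]-6-oxo-7,12-bis[(triethylsilyl)oxy]dodeca-2,10-dien-8-ynoate
Product: 19 methyl (2Z,4S,5R,7S,10E)-10-{[(tert-butyldiphenylsilyl)oxy]methyl}-2-(chloromethyl)-7-methyl-5-[(3-methylbutanoyl)oxy]-6-oxo-4,7,12-tris[(triethylsilyl)oxy]dodeca-2,10-dien-8-ynoate
Conditions: triethylsilyl trifluoromethanesulfonate (1.2 equiv), 2,6-lutidine (2 equiv), CH2Cl2, −78 °C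
Reagents that add atoms: triethylsilyl trifluoromethanesulfonate, CC[Si](CC)(CC)OS(=O)(=O)C(F)(F)F
Why: Low-temperature silylation masks O8 so that it is neither oxidized in step 12 nor able to compete for the lactone in step 13; the non-nucleophilic base spares the allylic chloride.

Step 11
Reactants: 19 methyl (2Z,4S,5R,7S,10E)-10-{[(tert-butyldiphenylsilyl)oxy]methyl}-2-(chloromethyl)-7-methyl-5-[(3-methylbutanoyl)oxy]-6-oxo-4,7,12-tris[(triethylsilyl)oxy]dodeca-2,10-dien-8-ynoate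
Product: 20 methyl (2Z,4S,5R)-5-{(2S)-5-[(2Z)-1-[(tert-butyldiphenylsilyl)oxy]-4-[(triethylsilyl)oxy]but-2-en-2-yl]-2-methyl-3-oxo-2,3-dihydrofuran-2-yl}-2-(chloromethyl)-5-[(3-methylbutanoyl)oxy]-4-[(triethylsilyl)oxy]pent-2-enoate
Conditions: AuCl3 (5 mol %), MeOH (1.5 equiv), CH2Cl2, 0 °C → rt
Reagents that add atoms: none
Why: Gold-catalysed carbonyl–alkyne heterocyclization followed by a 1,2-methyl shift (α-ketol-type, Kirsch furanone synthesis): the C10 ketone oxygen adds 5-endo to the activated alkyne, methyl migrates suprafacially from C1 to the oxocarbenium carbon while the silyl group is passed to methanol, so the (S)-carbinol centre is transferred into the (S)-quaternary C10 and C1 becomes the furanone carbonyl.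

Step 12
Reactants: 20 methyl (2Z,4S,5R)-5-{(2S)-5-[(2Z)-1-[(tert-butyldiphenylsilyl)oxy]-4-[(triethylsilyl)oxy]but-2-en-2-yl]-2-methyl-3-oxo-2,3-dihydrofuran-2-yl}-2-(chloromethyl)-5-[(3-methylbutanoyl)oxy]-4-[(triethylsilyl)oxy]pent-2-enoate
Product: 21 methyl (2Z,4S,5R)-5-{(2S)-5-[(2Z)-1-[(tert-butyldiphenylsilyl)oxy]-4-oxobut-2-en-2-yl]-2-methyl-3-oxo-2,3-dihydrofuran-2-yl}-2-(chloromethyl)-5-[(3-methylbutanoyl)oxy]-4-[(triethylsilyl)oxy]pent-2-enoate
Conditions: (COCl)2, DMSO, CH2Cl2, −78 → −40 °C; Et3N, −78 → −20 °C; used at once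
Reagents that add atoms: none
Why: Swern conditions convert a primary triethylsilyl ether directly into the aldehyde while the secondary triethylsilyl and the tert-butyldiphenylsilyl ethers survive; low temperature preserves the (Z)-enal.

Step 13
Reactants: 21 methyl (2Z,4S,5R)-5-{(2S)-5-[(2Z)-1-[(tert-butyldiphenylsilyl)oxy]-4-oxobut-2-en-2-yl]-2-methyl-3-oxo-2,3-dihydrofuran-2-yl}-2-(chloromethyl)-5-[(3-methylbutanoyl)oxy]-4-[(triethylsilyl)oxy]pent-2-enoate
Product: 24 (4Z,6R,7R,8S,9R,10S)-15-[(tert-butyldiphenylsilyl)oxy]-8-hydroxy-9-[(3-methylbutanoyl)oxy]-1-oxo-3,10-epoxygermacra-2,4,11(13)-trien-12,6-olide, via macrocyclic hydroxy ester 22 (not isolated), via triethylsilyl lactone 23 (not isolated)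
Conditions: CrCl2 (8 equiv), THF/DMF 5:1, 0.003 M, rt; then PPTS (0.3 equiv), MeOH, 0 °C → rt
Reagents that add atoms: none
Why: Nozaki–Hiyama-type intramolecular allylation: the allylchromium species from the allylic chloride adds through its γ-carbon (C7) to the aldehyde in a cyclic transition state and closes the ten-membered ring; the macrocyclic transition state of least transannular strain is expected to place H6 and H7 anti (trans-lactone, as in chromium-mediated closures of other germacranolides; 6R,7S; the 7R label of 24 reflects only a priority change), after which the chromium alkoxide lactonizes onto the methyl ester and mild acid methanolysis removes the secondary silyl ether.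

Step 14
Reactants: 24 (4Z,6R,7R,8S,9R,10S)-15-[(tert-butyldiphenylsilyl)oxy]-8-hydroxy-9-[(3-methylbutanoyl)oxy]-1-oxo-3,10-epoxygermacra-2,4,11(13)-trien-12,6-olide, 25 2-methylprop-2-enoyl chloride
Product: 26 (4Z,6R,7S,8S,9R,10S)-15-[(tert-butyldiphenylsilyl)oxy]-8-[(2-methylprop-2-enoyl)oxy]-9-[(3-methylbutanoyl)oxy]-1-oxo-3,10-epoxygermacra-2,4,11(13)-trien-12,6-olide
Conditions: Et3N (2 equiv), DMAP (10 mol %), CH2Cl2, 0 °C
Reagents that add atoms: none
Why: DMAP-catalysed acylation of the only free hydroxyl; no stereocentre is touched.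

Step 15
Reactants: 26 (4Z,6R,7S,8S,9R,10S)-15-[(tert-butyldiphenylsilyl)oxy]-8-[(2-methylprop-2-enoyl)oxy]-9-[(3-methylbutanoyl)oxy]-1-oxo-3,10-epoxygermacra-2,4,11(13)-trien-12,6-olide
Product: 27 (4Z,6R,7S,8S,9R,10S)-15-hydroxy-8-[(2-methylprop-2-enoyl)oxy]-9-[(3-methylbutanoyl)oxy]-1-oxo-3,10-epoxygermacra-2,4,11(13)-trien-12,6-olide (CNP0552093.1)
Conditions: HF·pyridine, pyridine, THF, 0 °C → rt
Reagents that add atoms: none
Why: Fluoride desilylation under buffered, non-basic conditions spares the methacrylate, the α-methylene lactone and the furanone.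

## Compound list

1 | but-2-yne-1,4-diol | OCC#CCO | starting material
2 | 4-[(tert-butyldiphenylsilyl)oxy]but-2-yn-1-ol | OCC#CCO[Si](c1ccccc1)(c1ccccc1)C(C)(C)C | intermediate
3 | (Z)-4-[(tert-butyldiphenylsilyl)oxy]-3-iodobut-2-en-1-ol | OC/C=C(/CO[Si](c1ccccc1)(c1ccccc1)C(C)(C)C)I | intermediate
4 | 2,2-dimethoxyacetaldehyde | COC(OC)C=O | starting material
5 | methyl prop-2-enoate | C=CC(=O)OC | starting material
6 | methyl 2-(1-hydroxy-2,2-dimethoxyethyl)prop-2-enoate (racemic) | C=C(C(=O)OC)C(O)C(OC)OC | intermediate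
7 | methyl (Z)-2-(chloromethyl)-4,4-dimethoxybut-2-enoate | COC(OC)/C=C(\CCl)C(=O)OC | intermediate
8 | methyl (Z)-2-(chloromethyl)-4-oxobut-2-enoate | O=C/C=C(\CCl)C(=O)OC | intermediate
9 | butane-2,3-dione | CC(=O)C(C)=O | starting material
10 | ethynyltrimethylsilane | C#C[Si](C)(C)C | starting material
11 | (S)-3-hydroxy-3-methyl-5-(trimethylsilyl)pent-4-yn-2-one | CC(=O)[C@@](C)(O)C#C[Si](C)(C)C | intermediate
12 | (S)-3-hydroxy-3-methylpent-4-yn-2-one | CC(=O)[C@@](C)(O)C#C | intermediate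
13 | (3S,6E)-6-{[(tert-butyldiphenylsilyl)oxy]methyl}-3,8-dihydroxy-3-methyloct-6-en-4-yn-2-one | CC(=O)[C@@](C)(O)C#C/C(CO[Si](c1ccccc1)(c1ccccc1)C(C)(C)C)=C\CO | intermediate
14 | (3S,6E)-6-{[(tert-butyldiphenylsilyl)oxy]methyl}-3-methyl-3,8-bis[(triethylsilyl)oxy]oct-6-en-4-yn-2-one | CC(=O)[C@@](C)(O[Si](CC)(CC)CC)C#C/C(CO[Si](c1ccccc1)(c1ccccc1)C(C)(C)C)=C\CO[Si](CC)(CC)CC | intermediate
15 | (5S,8E)-8-{[(tert-butyldiphenylsilyl)oxy]methyl}-1,1,1-trifluoro-5-methyl-5,10-bis[(triethylsilyl)oxy]dec-8-en-6-yne-2,4-dione | O=C(CC(=O)[C@@](C)(O[Si](CC)(CC)CC)C#C/C(CO[Si](c1ccccc1)(c1ccccc1)C(C)(C)C)=C\CO[Si](CC)(CC)CC)C(F)(F)F | intermediate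
16 | (3S,6E)-6-{[(tert-butyldiphenylsilyl)oxy]methyl}-1-diazo-3-methyl-3,8-bis[(triethylsilyl)oxy]oct-6-en-4-yn-2-one | [N-]=[N+]=CC(=O)[C@@](C)(O[Si](CC)(CC)CC)C#C/C(CO[Si](c1ccccc1)(c1ccccc1)C(C)(C)C)=C\CO[Si](CC)(CC)CC | intermediate
17 | 3-methylbutanoic acid | CC(C)CC(=O)O | starting material
18 | methyl (2Z,4S,5R,7S,10E)-10-{[(tert-butyldiphenylsilyl)oxy]methyl}-2-(chloromethyl)-4-hydroxy-7-methyl-5-[(3-methylbutanoyl)oxy]-6-oxo-7,12-bis[(triethylsilyl)oxy]dodeca-2,10-dien-8-ynoate | COC(=O)/C(CCl)=C/[C@H](O)[C@@H](OC(=O)CC(C)C)C(=O)[C@@](C)(O[Si](CC)(CC)CC)C#C/C(CO[Si](c1ccccc1)(c1ccccc1)C(C)(C)C)=C\CO[Si](CC)(CC)CC | intermediate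
19 | methyl (2Z,4S,5R,7S,10E)-10-{[(tert-butyldiphenylsilyl)oxy]methyl}-2-(chloromethyl)-7-methyl-5-[(3-methylbutanoyl)oxy]-6-oxo-4,7,12-tris[(triethylsilyl)oxy]dodeca-2,10-dien-8-ynoate | COC(=O)/C(CCl)=C/[C@H](O[Si](CC)(CC)CC)[C@@H](OC(=O)CC(C)C)C(=O)[C@@](C)(O[Si](CC)(CC)CC)C#C/C(CO[Si](c1ccccc1)(c1ccccc1)C(C)(C)C)=C\CO[Si](CC)(CC)CC | intermediate
20 | methyl (2Z,4S,5R)-5-{(2S)-5-[(2Z)-1-[(tert-butyldiphenylsilyl)oxy]-4-[(triethylsilyl)oxy]but-2-en-2-yl]-2-methyl-3-oxo-2,3-dihydrofuran-2-yl}-2-(chloromethyl)-5-[(3-methylbutanoyl)oxy]-4-[(triethylsilyl)oxy]pent-2-enoate | COC(=O)/C(CCl)=C/[C@H](O[Si](CC)(CC)CC)[C@@H](OC(=O)CC(C)C)[C@]1(C)OC(/C(CO[Si](c2ccccc2)(c2ccccc2)C(C)(C)C)=C\CO[Si](CC)(CC)CC)=CC1=O | intermediate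
21 | methyl (2Z,4S,5R)-5-{(2S)-5-[(2Z)-1-[(tert-butyldiphenylsilyl)oxy]-4-oxobut-2-en-2-yl]-2-methyl-3-oxo-2,3-dihydrofuran-2-yl}-2-(chloromethyl)-5-[(3-methylbutanoyl)oxy]-4-[(triethylsilyl)oxy]pent-2-enoate | COC(=O)/C(CCl)=C/[C@H](O[Si](CC)(CC)CC)[C@@H](OC(=O)CC(C)C)[C@]1(C)OC(/C(CO[Si](c2ccccc2)(c2ccccc2)C(C)(C)C)=C\C=O)=CC1=O | intermediate
22 | methyl (4Z,6R,7S,8S,9R,10S)-15-[(tert-butyldiphenylsilyl)oxy]-6-hydroxy-9-[(3-methylbutanoyl)oxy]-1-oxo-8-[(triethylsilyl)oxy]-3,10-epoxygermacra-2,4,11(13)-trien-12-oate | CC[Si](CC)(CC)O[C@H]1[C@@H](C(=C)C(=O)OC)[C@H](O)/C=C(/CO[Si](c3ccccc3)(c3ccccc3)C(C)(C)C)C2=CC(=O)[C@@](C)(O2)[C@@H]1OC(=O)CC(C)C | intermediate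
23 | (4Z,6R,7S,8S,9R,10S)-15-[(tert-butyldiphenylsilyl)oxy]-9-[(3-methylbutanoyl)oxy]-1-oxo-8-[(triethylsilyl)oxy]-3,10-epoxygermacra-2,4,11(13)-trien-12,6-olide | CC[Si](CC)(CC)O[C@H]1[C@H]2C(=C)C(=O)O[C@@H]2/C=C(/CO[Si](c3ccccc3)(c3ccccc3)C(C)(C)C)C2=CC(=O)[C@@](C)(O2)[C@@H]1OC(=O)CC(C)C | intermediate
24 | (4Z,6R,7R,8S,9R,10S)-15-[(tert-butyldiphenylsilyl)oxy]-8-hydroxy-9-[(3-methylbutanoyl)oxy]-1-oxo-3,10-epoxygermacra-2,4,11(13)-trien-12,6-olide | O[C@H]1[C@H]2C(=C)C(=O)O[C@@H]2/C=C(/CO[Si](c3ccccc3)(c3ccccc3)C(C)(C)C)C2=CC(=O)[C@@](C)(O2)[C@@H]1OC(=O)CC(C)C | intermediate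
25 | 2-methylprop-2-enoyl chloride | C=C(C)C(=O)Cl | starting material
26 | (4Z,6R,7S,8S,9R,10S)-15-[(tert-butyldiphenylsilyl)oxy]-8-[(2-methylprop-2-enoyl)oxy]-9-[(3-methylbutanoyl)oxy]-1-oxo-3,10-epoxygermacra-2,4,11(13)-trien-12,6-olide | C=C(C)C(=O)O[C@H]1[C@H]2C(=C)C(=O)O[C@@H]2/C=C(/CO[Si](c3ccccc3)(c3ccccc3)C(C)(C)C)C2=CC(=O)[C@@](C)(O2)[C@@H]1OC(=O)CC(C)C | intermediate
27 | (4Z,6R,7S,8S,9R,10S)-15-hydroxy-8-[(2-methylprop-2-enoyl)oxy]-9-[(3-methylbutanoyl)oxy]-1-oxo-3,10-epoxygermacra-2,4,11(13)-trien-12,6-olide (CNP0552093.1) | C=C(C)C(=O)O[C@H]1[C@H]2C(=C)C(=O)O[C@@H]2/C=C(/CO)C2=CC(=O)[C@@](C)(O2)[C@@H]1OC(=O)CC(C)C | target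

## Step count and risks

Total step count: 15. Longest linear sequence: 12 steps (steps 1, 2, 6–15). Steps 3–4 and step 5 are side branches.

The three steps most likely to fail:

Step 5 (new mono-alkynylation; risks are base-induced self-condensation of the diketone and low enantioselectivity). The fallback uses known chemistry and sets out from 10. The reported Zn(OTf)2/Et3N/amino alcohol alkynylation of an α-keto ester is run with 10 and methyl 2-oxopropanoate F1 in place of the diketone. F1 gives under these conditions methyl (S)-2-hydroxy-2-methyl-4-(trimethylsilyl)but-3-ynoate F2 as the adduct. F2 is converted by MeNH(OMe)·HCl and i-PrMgCl in THF into (S)-2-hydroxy-N-methoxy-N,2-dimethyl-4-(trimethylsilyl)but-3-ynamide F3 as the Weinreb amide. F3 reacts with MeMgBr to give the methyl ketone, which is compound 11, where the route is rejoined (K2CO3/MeOH to 12).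

Step 9 (new three-component coupling; risks are 1,2-proton shift outrunning the aldol trapping and low diastereocontrol). The fallback uses known chemistry and sets out from 16. Rh2(OAc)4-catalysed O–H insertion with 17 alone gives (3S,6E)-6-{[(tert-butyldiphenylsilyl)oxy]methyl}-3-methyl-2-oxo-3,8-bis[(triethylsilyl)oxy]oct-6-en-4-yn-1-yl 3-methylbutanoate F4 as an isolable α-acyloxy ketone. F4 is converted into its (Z)-boron enolate (Bu2BOTf or diisopinocampheylboron triflate, i-Pr2NEt, CH2Cl2, −78 °C), which undergoes a syn-selective aldol addition to 8 and returns to the route at 18.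

Step 13 (macrocyclization; risks are oligomerization and the wrong C6/C7 diastereomer, since acyclic (Z)-2-(halomethyl)enoates usually favour cis-lactones).

Further compounds
F1 | step 5 | methyl 2-oxopropanoate | CC(=O)C(=O)OC
F2 | step 5 | methyl (S)-2-hydroxy-2-methyl-4-(trimethylsilyl)but-3-ynoate | COC(=O)[C@@](C)(O)C#C[Si](C)(C)C
F3 | step 5 | (S)-2-hydroxy-N-methoxy-N,2-dimethyl-4-(trimethylsilyl)but-3-ynamide | CON(C)C(=O)[C@@](C)(O)C#C[Si](C)(C)C
F4 | step 9 | (3S,6E)-6-{[(tert-butyldiphenylsilyl)oxy]methyl}-3-methyl-2-oxo-3,8-bis[(triethylsilyl)oxy]oct-6-en-4-yn-1-yl 3-methylbutanoate | CC(C)CC(=O)OCC(=O)[C@@](C)(O[Si](CC)(CC)CC)C#C/C(CO[Si](c1ccccc1)(c1ccccc1)C(C)(C)C)=C\CO[Si](CC)(CC)CC
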